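At early times the alpha flask lags. Only 0.4 % of its free monomer is in chains at 8.00 min, and its gain per minute up to then is smaller than its gain per minute between 40.0 min and 50.0 min. The late interval is therefore the better reading of what a charged pre-initiator can do.

| flask | free monomer | pre-initiator | temperature | remark | time |
|---|---|---|---|---|---|
| alpha | 0.025 M | 0.2 mol% | 130 °C | run made earlier |  |
| blue | 0.050 M | 0.2 mol% | 130 °C |  | 8.0 h |
| grey | 0.050 M | 0.2 mol% | 115 °C |  | 8.0 h |
| green | 0.050 M | 0.2 mol% | 100 °C |  | 8.0 h |

alpha run (percent of the free monomer charged): time / min: monomer in chains / % = 2.50: 0.1; 8.00: 0.4; 15.0: 1.1; 20.0: 2.0; 30.0: 4.6; 40.0: 7.8; 50.0: 11.5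

(standard deviation of a reading: 0.5 percentage points)

- the earlier runs do not show what temperature does; that part of a forecast is a guess
- no earlier run changes the charge of pre-initiator; that part of a forecast is a guess

* the flask that comes out highest in amount of monomer in chains, in percent of the free monomer charged, or "all alike" when all lie within 1.5 percentage points (blue / grey / green / all alike)
* monomer in chains at the end, in percent of the free monomer charged, blue
* monomer in chains at the end, in percent of the free monomer charged, grey
* monomer in chains at the end, in percent of the free monomer charged, green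

The decision for the next run is whether 0.2 mol% of pre-initiator can serve for 8.0 h at 0.050 M, or whether more must be charged. The way to decide is to count turnovers. At this loading, each charged pre-initiator has to carry 500 monomer units for full conversion.

In its last interval, alpha loses free monomer with a pseudo-first-order constant of 0.00410 min⁻¹. Dividing this by the charged pre-initiator, 5.00 × 10⁻⁵ M, gives the turnover constant 81.9 L mol⁻¹ min⁻¹, the turnovers per charged pre-initiator per minute and per mole per litre of free monomer. It is a reading from two points, each good to 0.5 percentage points.

Blue holds twice the pre-initiator of alpha, so this reckoning gives a constant of 0.00819 min⁻¹ and 98.0 % in chains at 8.0 h. That figure leans high, since it has each charged pre-initiator working from the first minute to the last. A figure that leans high does not show that the loading serves, so blue is run as written, as the test of that loading. Grey and green rest on a guess about temperature, and blue is expected highest.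

The forecast, holding that “the active species builds up slowly from the pre-initiator”, gives 96 % for blue, 94 % for grey and 68 % for green, with blue highest.

The flasks give 79.6 % in blue, 59.1 % in grey and 24.2 % in green, so blue comes out highest.

    free monomer + initiator → living end + monomer in chains (k = 0.0140 L mol⁻¹ s⁻¹, Ea = 81.0 kJ mol⁻¹)
    free monomer + living end → monomer in chains + living end, rate k2*[living end]*[free monomer] (k = 0.210 L mol⁻¹ s⁻¹, Ea = 75.0 kJ mol⁻¹)
    monomer in chains + initiator ⇌ isomer of the product + initiator, rate k3*[initiator]*[monomer in chains] forward; the back reaction follows from the equilibrium constant (K = 0.460, k = 0.150 L mol⁻¹ s⁻¹, Ea = 77.0 kJ mol⁻¹, ΔH = −19.0 kJ mol⁻¹)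
    living end + free monomer → dead end (k = 3.60 × 10⁻⁴ L mol⁻¹ s⁻¹, Ea = 79.0 kJ mol⁻¹)
    pre-initiator → initiator (k = 7.40 × 10⁻⁵ s⁻¹, Ea = 128 kJ mol⁻¹)
    (constants at 100 °C)

In blue at 8.00 h, [living end] is 2.50 × 10⁻⁵ M, a quarter of the pre-initiator charged. Applied to the mean of [living end] at 4.00 h and 8.00 h, the turnover constant 81.9 L mol⁻¹ min⁻¹ takes blue's 35.5 % of free monomer at 4.00 h down to 18.8 %, and blue holds 20.1 %. Green, over the same hours and counted the same way, shows a constant of 13.1 L mol⁻¹ min⁻¹, smaller than 81.9 L mol⁻¹ min⁻¹.

The runs are calculated with constants of no real substance; the scatter is artificial.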